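If a transfer agent stops the chains that an initiator starts, then with substrate, partner and initiator charged alike the target made in a given time should go as one over c(transfer agent), and we test that on the four new flasks.

| setting | birch | alder | maple | south | north-west | north-east | north |
|---|---|---|---|---|---|---|---|
| substrate | 0.50 M | 0.50 M | 0.50 M | 0.50 M | 0.50 M | 0.50 M | 0.50 M |
| partner | 2.5 M | 2.5 M | 2.5 M | 2.50 M | 2.50 M | 2.50 M | 2.50 M |
| transfer agent | 0.041 M | 0.28 M | 1.1 M | 0.0500 M | 0.150 M | 0.500 M | 1.50 M |
| initiator | 25 mM | 25 mM | 25 mM | 25 mM | 25 mM | 25 mM | 25 mM |
| remark | run made earlier | run made earlier | run made earlier |  |  |  |  |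
| time |  |  |  | 2.5 min | 2.5 min | 2.5 min | 2.5 min |

| run | time / s | target / % | substrate / % |
|---|---|---|---|
| birch | 20.0 | 4.5 | 97.7 |
| birch | 40.0 | 5.1 | 93.5 |
| birch | 60.0 | 8.2 | 89.1 |
| birch | 80.0 | 10.4 | 86.0 |
| alder | 10.0 | 0 | 99.5 |
| alder | 15.0 | 0.4 | 99.4 |
| alder | 30.0 | 0.1 | 96.8 |
| alder | 80.0 | 0 | 97.7 |
| maple | 20.0 | 0 | 99.1 |
| maple | 40.0 | 0 | 99.5 |
| maple | 60.0 | 1.8 | 98.5 |
| maple | 80.0 | 0.9 | 97.8 |

(each reading ± 1 percentage point)

1. amount of target at the end, in percent of the substrate charged for south, north-west, north-east, north, in this order
2. the shape of the row from first to last (falls, then rises / rises all the way / rises, then falls / hardly changes / falls all the way)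

- "hardly changes" means that all values lie within two and a half points (for a concentration: within two and a half percent of the largest)

We take the chain carriers as settled (the steady-state approximation). They are born at the pace of the initiator, whose charge is the same in every flask, and if they die at a pace proportional to c(transfer agent), their level and the target rate both go as one over c(transfer agent). Birch has a stronger last reading than alder and maple: 10.4% target after 80.0 s at 0.041 M gives 5.33 × 10⁻⁵ M s⁻¹ for the agent product, the fraction of charged substrate turned into target per unit time, multiplied by c(transfer agent). This is a reading, with the scatter of its 1 percentage point. After 80.0 s it asks 1.52% of alder, which read 0%, and after 80.0 s it asks 0.388% of maple, which read 0.9%, so neither run speaks against it.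

Multiplying by 2.5 min and dividing by each c(transfer agent), we expect 16.0%, 5.33%, 1.60% and 0.533% from south to north.

The forecast, reasoning that “the agent intercepts the chain”, gave 15%, 2.5%, 0.6% and 0.5%, a row that falls all the way. In north-west and north-east it stands lower than our figures.

The flasks give 12.4%, 3.52%, 1.01% and 0.332%, a row that falls all the way, so the forecast held in row and shape.

    partner + first chain carrier → target + second chain carrier (k = 5500 L mol⁻¹ s⁻¹)
    2 idle radical → ended radicals (k = 2.00 × 10⁸ L mol⁻¹ s⁻¹)
    transfer agent + first chain carrier → side product + idle radical (kL = 72700 L mol⁻¹ s⁻¹)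
    substrate + initiating radical → capped initiator + first chain carrier (k = 2.29 × 10⁵ L mol⁻¹ s⁻¹)
    2 first chain carrier → ended chains (k = 1.20 × 10⁸ L mol⁻¹ s⁻¹)
    initiator → 2 initiating radical (k = 0.00307 s⁻¹)
    substrate + second chain carrier → released group + first chain carrier (k = 19500 L mol⁻¹ s⁻¹)
    target → over-reaction product (k = 0.00450 s⁻¹)

In south, taken net, target was made 3.49 times faster than it was used up at 1.24 min, and at the end 4.68% over-reaction product stands beside 12.4% target. Target and over-reaction product together come to 17.1% in south, where the agent product gave 16.0%, and to 0.468% in north, where it gave 0.533%.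

Readings and results come from a simulation for substances that don't exist; scatter was added.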